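(The earlier runs and the new flask were computed with constants of no real substance; noise was put on by code.)

The closed vessel keeps J for the whole run, and while D is still being used, J can pass on to Z, which no reading shows. The share of J therefore has to be bracketed from what the readings do show.

| flask | D | L | remark | time |
|---|---|---|---|---|
| grey | 0.016 M | 0.45 M | run made earlier |  |
| ochre | 0.17 M | 0.45 M | run made earlier |  |
| red | 1.4 M | 0.45 M | run made earlier |  |
| eta | 0.020 M | 0.450 M |  | 2.0 min |
| alpha | 0.060 M | 0.450 M |  | 2.0 min |
| beta | 0.15 M | 0.450 M |  | 2.0 min |
| epsilon | 0.50 M | 0.450 M |  | 2.0 min |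
| gamma | 1.5 M | 0.450 M |  | 2.0 min |

- grey (time / s: J / %, E / %): 15.0: 28.1, 0.4; 30.0: 47.6, 0; 50.0: 65.3, 0; 60.0: 70.6, 0.1; 80.0: 79.7, 0.3
- ochre (time / s: J / %, E / %): 10.0: 19.3, 0.2; 12.0: 22.3, 0; 25.0: 39.7, 0.2; 40.0: 53.0, 0.1; 80.0: 73.6, 0.6
- red (time / s: J / %, E / %): 10.0: 14.8, 1.5; 12.0: 16.8, 2.0; 25.0: 24.2, 2.7; 40.0: 27.4, 4.2; 80.0: 30.4, 8.4

(standard deviation of a reading: 0.3 percentage points)

- a species is counted by the D in it: one E counts as two
- steps that have been proposed: D + L -> J; D -> Q; J <-> Z; 2 D -> E
- "hardly changes" means that all values lie within two and a half points (for a concentration: within two and a half percent of the largest)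

1. share of J in all that became J or E or Z for eta, alpha, beta, epsilon, gamma, in this order
2. how the row runs (falls, then rises / rises all the way / falls all the way / hardly changes / rises, then falls)

In grey, D is scarce against L, so D falls pseudo-first-order, and the first reading gives a rate constant of 0.0220 s⁻¹. That constant predicts 82.8% converted at 80.0 s, but J reads 79.7%, a shortfall of 3.1 percentage points. J had been present for an average exposure of 42.4 s. Their ratio gives a reading of the forward half-life of J, 15.9 min, with the way back not counted.

For eta, E stays within the scatter of grey, so the share is J over J plus Z. If J stood from the start for 2.0 min, the share would be 91.6%, which is the bound from below. Real exposure gives 93.9%. With the shortfall taken at 0.5 of its reading, the bound from above is 96.9%.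

At the other end, L is the limiting reagent in gamma, so J and Z together stop at 30.0%. E lies between red's 8.4% and that reading scaled by time and charge, 13.5%. The share in gamma therefore lies between 64.8% and 73.4%, and the row should fall.

The forecast, holding that “the loss comes from J itself”, gives 94.3%, 94%, 93.7%, 91% and 67%, and says the row falls all the way. Both of its ends stand inside the brackets.

The flask gives 95.2%, 95.1%, 94.8%, 92.3% and 69.2%, and the row falls all the way; both ends again lie inside the brackets.

    D + L → J (k = 0.0490 M⁻¹ s⁻¹)
    D → Q (k = 2.90 × 10⁻⁶ s⁻¹)
    J ⇌ Z (K = 0.240, k = 6.60 × 10⁻⁴ s⁻¹)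
    2 D → E (k = 6.40 × 10⁻⁴ M⁻¹ s⁻¹)

In eta, the forward half-life of J by the turning into Z is 18 min, long against the 2.0 min of the run, and at that time J is still made 3.52 times faster than it is used up. Eta then holds 87.9% J against 4.36% Z. Over the second minute in eta, the half-life of 15.9 min read from grey and the mean J give a forward gain of Z of 3.5 points, the forward constant of the scheme gives 3.1 points, and Z, with the way back counted, goes from 1.62% to 4.36%. In beta the same two reckonings, again forward only, give 3.3 points and 3 points, and Z goes from 1.53% to 4.10%.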